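The earlier runs and the new flask are simulated for an exercise; scatter was added.

Late in Friday's run the starting material was falling slowly, so the figure I needed for 10 h was the tail of a decay. This flask is Friday's recipe, followed further.

all flasks: starting material 0.80 M

| run | reagent | remark | time |
|---|---|---|---|
| Friday's | 0.88 M | the very flask that is asked about, followed so far |  |
| flask | 0.880 M |  | 10 h |

Friday's run (percent of the starting material charged)

| time / h | starting material / % | mono adduct / % | bis adduct / % |
|---|---|---|---|
| 0.500 | 76 | 28 | 2 |
| 1.00 | 65 | 37 | 0 |
| 1.50 | 62 | 41 | 0 |
| 2.50 | 48 | 48 | 2 |
| 3.00 | 50 | 51 | 2 |
| 4.00 | 45 | 56 | 0 |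

(readings scatter by 2 percentage points)

- starting material at 10 h, in percent of the starting material charged
- mono adduct at 10 h, in percent of the starting material charged
- bis adduct at 10 h, in percent of the starting material charged
- triple product at 10 h, in percent of the starting material charged

- what was read earlier has a scatter of 2 percentage points, one standard deviation
- candidate steps: starting material + reagent -> mono adduct; reagent + mono adduct -> bis adduct; reagent + bis adduct -> triple product; reagent + triple product -> tetra adduct; 2 reagent -> homo dimer

First I took the main step by itself: starting material plus reagent gives mono adduct, with nearly equal charges. The first reading gives a second-order constant of 0.789 M⁻¹ h⁻¹, and that picture leaves 13.7 % of the starting material at 10 h. The readings disagree: near 3.38 h it stood at about 0.376 M and fell at just 0.0256 M h⁻¹.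

Next I added the loss of reagent to homo dimer. Dividing that fall by the constant and the level gave about 0.0862 M of reagent left, a rough value, since the slope rests on readings with a scatter of 2 percentage points. I treated the remaining reagent as pseudo-first-order, with a time constant of 3.37 h against the starting material. By 10 h this estimate leaves 0.0121 M, far less than the charge, so I counted the whole charge of reagent as used.

For the tail I read from Friday's run a capture share of 53.4 %, the starting material converted per reagent gone. I assumed the remaining reagent divides in the same way. Applying the share to the whole charge of reagent left 41.2 % of the starting material.

Last came the small correction. The bis adduct readings average 1.00 %, so I took that from the converted part, which gave 57.8 % mono adduct, and I expected no readable triple product.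

The forecast gave 33 % starting material, 65 % mono adduct, 1.5 % bis adduct and 0 % triple product, with “uncertainty mainly in how much reagent survives”; its starting material is lower than mine.

The flask gave 40.9 % starting material, 58.3 % mono adduct, 0.792 % bis adduct and 0.0427 % triple product.

    starting material + reagent → mono adduct (k = 0.977 M⁻¹ h⁻¹)
    reagent + mono adduct → bis adduct (k = 0.0271 M⁻¹ h⁻¹)
    reagent + bis adduct → triple product (k = 0.163 M⁻¹ h⁻¹)
    reagent + triple product → tetra adduct (k = 0.0190 M⁻¹ h⁻¹)
    2 reagent → homo dimer (k = 0.666 M⁻¹ h⁻¹)

This flask's capture share, taken per reagent charged, came to 53.8 %, against my 53.4 % from the readings. The step from two reagent to homo dimer is the main reason that mono adduct ended at 58.3 %: the same flask without that step reached 87.4 %. In the neighbour flask with 1.5 M of reagent, 26.4 % of the starting material remained, so its capture share per reagent charged was 39.2 %.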